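**Retrosynthetic overview**

- Target ⇒ trans-diaxial methanolysis of a cis-epoxide placed by the C1′ tertiary hydroxyl ⇒ a 1-substituted cyclohex-3-en-1-ol carrying all other hydroxyls free (no protecting groups).
- Rings B and C ⇒ one flask: formal [4+1] annulation of an ester-substituted o-quinone methide with a β-keto sulfoxonium ylide (C3–C2 and O–C2 bonds, ring B), then intramolecular umpolung allylation of the new 2-acyl ketone by the ylide's own allylic alcohol (C1′–C2′ bond, ring C).
- Pieces: ring A is bought as a dihydroferulate and armed at its free ortho carbon with a glyoxylate; C2 and the six carbons of ring C come from a vinyl butyrolactone and a sulfoxonium salt.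
- Order of ring formation: A (bought) → B → C (same operation). Stereocentres: C3 by catalyst, C2 by equilibration to trans, C1′ by chelation, C3′/C4′ by directed epoxidation and opening.

Assumption: the compounds marked starting material in the list are bought as such; carbons are labelled C2/C3 (dihydrofuran ring B) and C1′–C6′ (cyclohexane ring C), ring A being the arene.

**Step 1**
Reactants: 1 methyl 3-(4-hydroxy-3-methoxyphenyl)propanoate; 2 ethyl glyoxylate
Product: 3 ethyl 2-hydroxy-2-[2-hydroxy-3-methoxy-5-(3-methoxy-3-oxopropyl)phenyl]acetate (racemic)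
Conditions: EtMgBr (1.0 equiv), toluene, 0 °C; then 2 (toluene solution), 0 °C → rt; aq. NH4Cl
Reagents that add atoms: none
Why: Casiraghi-type ortho-specific hydroxyalkylation, in which the bromomagnesium phenoxide delivers the glyoxylate through a chelated six-membered transition state to the only free ortho carbon (para is blocked and the one equivalent of Grignard reagent is consumed by the phenol, so both esters survive); the new carbinol is racemic and becomes sp2 in step 4.

**Step 2**
Reactants: 3 ethyl 2-hydroxy-2-[2-hydroxy-3-methoxy-5-(3-methoxy-3-oxopropyl)phenyl]acetate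
Product: 4 ethyl 2-chloro-2-[2-hydroxy-3-methoxy-5-(3-methoxy-3-oxopropyl)phenyl]acetate (racemic)
Conditions: PPh3, N-chlorosuccinimide, THF, −20 → 0 °C; used crude
Reagents that add atoms: N-chlorosuccinimide, O=C1CCC(=O)N1Cl
Why: Appel-type deoxychlorination, in which the benzylic hydroxyl becomes an alkoxyphosphonium ion that chloride displaces under neutral conditions, leaving the phenol and the esters untouched; the stereocentre does not matter because it is erased in step 4.

**Step 3**
Reactants: 5 5-ethenyloxolan-2-one (racemic); 6 trimethylsulfoxonium iodide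
Product: 7 1-[dimethyl(oxo)-λ6-sulfanylidene]-5-hydroxyhept-6-en-2-one (racemic)
Conditions: KOtBu, THF, reflux; then 5, 0 °C → rt
Reagents that add atoms: none
Why: Corey-type acylation of dimethylsulfoxonium methylide by the lactone (ester to β-keto sulfoxonium ylide homologation), which opens the ring to the carbonyl-stabilised ylide and frees the allylic alcohol; the carbinol stays racemic because it is erased at the π-allyl stage of step 4.

**Step 4**
Reactants: 4 ethyl 2-chloro-2-[2-hydroxy-3-methoxy-5-(3-methoxy-3-oxopropyl)phenyl]acetate; 7 1-[dimethyl(oxo)-λ6-sulfanylidene]-5-hydroxyhept-6-en-2-one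
Product: 10 ethyl (2S,3S)-2-[(1S)-1-hydroxycyclohex-3-en-1-yl]-7-methoxy-5-(3-methoxy-3-oxopropyl)-2,3-dihydro-1-benzofuran-3-carboxylate, via o-quinone methide 8 (not isolated), via keto ester 9 (not isolated)
Conditions: 7 (1.05 equiv), 3-{[3,5-bis(trifluoromethyl)phenyl]amino}-4-{[(8α,9S)-6′-methoxycinchonan-9-yl]amino}cyclobut-3-ene-1,2-dione (10 mol%), K2CO3 (2 equiv), toluene, 0 °C → rt; then THF, Pd(PPh3)4 (5 mol%), Et2Zn (4 equiv), 0 °C → rt; aq. NH4Cl at 0 °C
Reagents that add atoms: none
Why: Proposed new method: K2CO3 eliminates HCl from 4 to give the ester-substituted o-quinone methide 8, which is held by the squaramide N–H bonds while the ylide carbon of 7 adds to the methide carbon on one face (sets C3, S), the phenoxide then displaces dimethyl sulfoxide at the α-keto carbon (5-exo-tet, ring B) and the enolisable C2 settles trans (2S) in 9; in the same flask zerovalent palladium ionises the allylic alcohol, Et2Zn converts the π-allyl into an allylzinc (umpolung) and the only unstrained intramolecular addition to the ketone goes through the distal allyl carbon (ring C), with zinc chelated between the ketone oxygen and the neighbouring ring-B and 7-methoxy oxygens so that the allyl arrives on the face syn to C2–H and C1′ is formed S; the closest known reaction types are the base-mediated and hydrogen-bond-catalysed asymmetric [4+1] annulations of o-quinone methides with sulfur ylides and the Tamaru-type palladium/Et2Zn Barbier allylation of carbonyls by allylic alcohols under Cram-chelate control.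

**Step 5**
Reactants: 10 ethyl (2S,3S)-2-[(1S)-1-hydroxycyclohex-3-en-1-yl]-7-methoxy-5-(3-methoxy-3-oxopropyl)-2,3-dihydro-1-benzofuran-3-carboxylate
Product: 11 (1S)-1-[(2S,3R)-3-(hydroxymethyl)-5-(3-hydroxypropyl)-7-methoxy-2,3-dihydro-1-benzofuran-2-yl]cyclohex-3-en-1-ol
Conditions: LiAlH4, THF, 0 °C → rt; H2O/aq. NaOH work-up
Reagents that add atoms: none
Why: LiAlH4 ester reduction takes both esters to primary alcohols while the isolated alkene and the aryl ether are inert; no stereocentre is formed, and C3 is reduced faster than it can epimerise (trans is also the stable arrangement).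

**Step 6**
Reactants: 11 (1S)-1-[(2S,3R)-3-(hydroxymethyl)-5-(3-hydroxypropyl)-7-methoxy-2,3-dihydro-1-benzofuran-2-yl]cyclohex-3-en-1-ol
Product: 13 target, via epoxide 12 (not isolated)
Conditions: VO(acac)2 (5 mol%), tBuOOH (1.2 equiv), CH2Cl2, 0 °C → rt; then MeOH, 10-camphorsulfonic acid (10 mol%), rt
Reagents that add atoms: tert-butyl hydroperoxide, CC(C)(C)OO; methanol, CO
Why: Hydroxyl-directed vanadium-catalysed epoxidation (the axial tertiary homoallylic hydroxyl delivers the peroxide to its own face, as with terpinen-4-ol) is followed by acid-catalysed trans-diaxial (Fürst–Plattner) methanolysis at C4′, the carbon remote from the carbinol in the conformer that keeps the large C1′ substituent equatorial, which sets 3′-OH cis to 1′-OH (3′S) and 4′-OMe trans to it (4′S).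

**Compound list**

1 | methyl 3-(4-hydroxy-3-methoxyphenyl)propanoate (methyl dihydroferulate) | COC(=O)CCc1ccc(O)c(OC)c1 | starting material
2 | ethyl glyoxylate (ethyl 2-oxoacetate) | CCOC(=O)C=O | starting material
3 | ethyl 2-hydroxy-2-[2-hydroxy-3-methoxy-5-(3-methoxy-3-oxopropyl)phenyl]acetate (racemic) | CCOC(=O)C(O)c1cc(CCC(=O)OC)cc(OC)c1O | intermediate
4 | ethyl 2-chloro-2-[2-hydroxy-3-methoxy-5-(3-methoxy-3-oxopropyl)phenyl]acetate (racemic) | CCOC(=O)C(Cl)c1cc(CCC(=O)OC)cc(OC)c1O | intermediate
5 | 5-ethenyloxolan-2-one (γ-vinyl-γ-butyrolactone; racemic) | C=CC1CCC(=O)O1 | starting material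
6 | trimethylsulfoxonium iodide | C[S+](C)(C)=O.[I-] | starting material
7 | 1-[dimethyl(oxo)-λ6-sulfanylidene]-5-hydroxyhept-6-en-2-one (racemic) | C=CC(O)CCC(=O)C=S(C)(C)=O | intermediate
8 | ethyl 2-[3-methoxy-5-(3-methoxy-3-oxopropyl)-2-oxocyclohexa-3,5-dien-1-ylidene]acetate (o-quinone methide) | CCOC(=O)C=C1C=C(CCC(=O)OC)C=C(OC)C1=O | intermediate
9 | ethyl (2S,3S)-2-(4-hydroxyhex-5-enoyl)-7-methoxy-5-(3-methoxy-3-oxopropyl)-2,3-dihydro-1-benzofuran-3-carboxylate (keto ester; both carbinol epimers) | COc1cc(CCC(=O)OC)cc2c1O[C@H](C(=O)CCC(O)C=C)[C@H]2C(=O)OCC | intermediate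
10 | ethyl (2S,3S)-2-[(1S)-1-hydroxycyclohex-3-en-1-yl]-7-methoxy-5-(3-methoxy-3-oxopropyl)-2,3-dihydro-1-benzofuran-3-carboxylate | COc1cc(CCC(=O)OC)cc2c1O[C@H]([C@]1(O)CCC=CC1)[C@H]2C(=O)OCC | intermediate
11 | (1S)-1-[(2S,3R)-3-(hydroxymethyl)-5-(3-hydroxypropyl)-7-methoxy-2,3-dihydro-1-benzofuran-2-yl]cyclohex-3-en-1-ol | COc1cc(CCCO)cc2c1O[C@H]([C@]1(O)CCC=CC1)[C@H]2CO | intermediate
12 | (1S,3S,6R)-3-[(2S,3R)-3-(hydroxymethyl)-5-(3-hydroxypropyl)-7-methoxy-2,3-dihydro-1-benzofuran-2-yl]-7-oxabicyclo[4.1.0]heptan-3-ol (epoxide syn to the tertiary hydroxyl) | COc1cc(CCCO)cc2c1O[C@H]([C@]1(O)CC[C@H]3O[C@H]3C1)[C@H]2CO | intermediate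
13 | (1S,3S,4S)-1-[(2S,3R)-3-(hydroxymethyl)-5-(3-hydroxypropyl)-7-methoxy-2,3-dihydro-1-benzofuran-2-yl]-4-methoxycyclohexane-1,3-diol | COc1cc(CCCO)cc2c1O[C@H]([C@]1(O)CC[C@H](OC)[C@@H](O)C1)[C@H]2CO | target

**Step count and risks**

Total steps: 6. Longest linear sequence: 5 (1 → 3 → 4 → 10 → 11 → 13).

The step most likely to fail is step 4. The ylide may add to 8 without the catalyst, which would erode the selectivity at C3, and the sense of induction must be found by experiment (the pseudo-enantiomer of the catalyst is the first remedy). Prolonged base contact can epimerise C3 of 9. The allylzinc closure may give poor regio- or facial control. The fallback sets out from 4 and comes back at 10; it puts the chirality on the ylide itself and closes ring C stepwise. Bought methyl pent-4-enoate and chloroiodomethane/MeLi (−78 °C) give 1-chlorohex-5-en-2-one F1. Quinidine or quinine (pseudo-enantiomer chosen for (2S,3S)-F3) quaternises it to N-(2-oxohex-5-en-1-yl)quinidinium or -quininium chloride F2. With 4 and Cs2CO3 in CH2Cl2 the ammonium ylide adds to 8 and the amine is expelled in the ring closure, giving ethyl (2S,3S)-7-methoxy-5-(3-methoxy-3-oxopropyl)-2-(pent-4-enoyl)-2,3-dihydro-1-benzofuran-3-carboxylate F3, which is isolated and can be recrystallised. Chelation-controlled Hosomi–Sakurai allylation (allyltrimethylsilane, TiCl4, −78 °C) gives ethyl (2S,3S)-2-[(4S)-4-hydroxyocta-1,7-dien-4-yl]-7-methoxy-5-(3-methoxy-3-oxopropyl)-2,3-dihydro-1-benzofuran-3-carboxylate F4. Ring-closing metathesis with the second-generation Grubbs catalyst then returns 10.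

The second is step 2. The free-phenol benzylic chloride 4 may lose HCl and oligomerise, or lactonise, before it is used. The fallback sets out from 3 and comes back at 8. Ac2O/pyridine gives the bench-stable ethyl 2-acetoxy-2-[2-acetoxy-3-methoxy-5-(3-methoxy-3-oxopropyl)phenyl]acetate F5. This is charged into step 4 in place of 4 together with one equivalent of MeOH: K2CO3/MeOH cleaves the aryl acetate and the phenoxide expels the benzylic acetate, releasing 8 slowly in the presence of 7.

The third is step 6. Acidic methanol could open the epoxide at C3′ as well, and the tetraol is polar and awkward to purify. The fallback sets out from 10 and comes back at 13; it moves the oxygenation ahead of the reduction, where the tertiary hydroxyl is the only free one. VO(acac)2/tBuOOH gives ethyl (2S,3S)-2-[(1S,3S,6R)-3-hydroxy-7-oxabicyclo[4.1.0]heptan-3-yl]-7-methoxy-5-(3-methoxy-3-oxopropyl)-2,3-dihydro-1-benzofuran-3-carboxylate F6. Ti(OiPr)4/MeOH then opens the epoxide; titanium bridges the C1′ alkoxide and the epoxide oxygen, so the C3′–O bond stays in the chelate and methanol enters at C4′, giving ethyl (2S,3S)-2-[(1S,3S,4S)-1,3-dihydroxy-4-methoxycyclohexyl]-7-methoxy-5-(3-methoxy-3-oxopropyl)-2,3-dihydro-1-benzofuran-3-carboxylate F7. LiAlH4 reduction of both esters gives 13.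

**Further compounds**

F1 | step 4 | 1-chlorohex-5-en-2-one | C=CCCC(=O)CCl
F2 | step 4 | N-(2-oxohex-5-en-1-yl)quinidinium or -quininium chloride (hand of the alkaloid not drawn) | COc1ccc2nccc(C(C3CC4CC[N+]3(CC(=O)CCC=C)CC4C=C)O)c2c1.[Cl-]
F3 | step 4 | ethyl (2S,3S)-7-methoxy-5-(3-methoxy-3-oxopropyl)-2-(pent-4-enoyl)-2,3-dihydro-1-benzofuran-3-carboxylate | COc1cc(CCC(=O)OC)cc2c1O[C@H](C(=O)CCC=C)[C@H]2C(=O)OCC
F4 | step 4 | ethyl (2S,3S)-2-[(4S)-4-hydroxyocta-1,7-dien-4-yl]-7-methoxy-5-(3-methoxy-3-oxopropyl)-2,3-dihydro-1-benzofuran-3-carboxylate | COc1cc(CCC(=O)OC)cc2c1O[C@H]([C@@](O)(CC=C)CCC=C)[C@H]2C(=O)OCC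
F5 | step 2 | ethyl 2-acetoxy-2-[2-acetoxy-3-methoxy-5-(3-methoxy-3-oxopropyl)phenyl]acetate | CCOC(=O)C(OC(C)=O)c1cc(CCC(=O)OC)cc(OC)c1OC(C)=O
F6 | step 6 | ethyl (2S,3S)-2-[(1S,3S,6R)-3-hydroxy-7-oxabicyclo[4.1.0]heptan-3-yl]-7-methoxy-5-(3-methoxy-3-oxopropyl)-2,3-dihydro-1-benzofuran-3-carboxylate | COc1cc(CCC(=O)OC)cc2c1O[C@H]([C@]1(O)CC[C@H]3O[C@H]3C1)[C@H]2C(=O)OCC
F7 | step 6 | ethyl (2S,3S)-2-[(1S,3S,4S)-1,3-dihydroxy-4-methoxycyclohexyl]-7-methoxy-5-(3-methoxy-3-oxopropyl)-2,3-dihydro-1-benzofuran-3-carboxylate | COc1cc(CCC(=O)OC)cc2c1O[C@H]([C@]1(O)CC[C@H](OC)[C@@H](O)C1)[C@H]2C(=O)OCC
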